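The C13 methyl and the C9–C10 bond stand 1,4 on ring C, which is the p-menthane pattern. (S)-Carvone therefore delivers ring C intact, and its isopropenyl group supplies C10, C1 and the oxygenated C20. The plan rests on cutting C5–C10 and C1–C2. One intramolecular Diels–Alder reaction between a C2=C3–C4=C5 silyloxydiene and the C10=C1 acrylate closes rings A and B and sets C5 and C10. It also leaves a regiodefined C3–C4 silyl enol ether that later accepts C19. The precursor is carvone dialkylated at C8 (methyl C17 and a three-carbon arm ending in the diene), with its isopropenyl methyl oxidised to a methyl ester.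

Key step: step 10

Numbering: diterpene numbering is used. C15 is the benzylic CH2 on C14, C16 the methyl on C13, C17 the methyl on C8, C18 the methyl on C4, C19 the lactone carbonyl on C4, and C20 the OCH2 on C10. β is the face of C17.

Remark on the chemistry: the SMILES is read as written, so C15 on C14 and the hydroxyl on C13 are both α (H14 and C16 are β). This cis pair is what a suprafacial addition to the α face of a C13=C14 alkene delivers.

Step 1
Reactants: 1 (S)-carvone; 2 iodomethane
Product: 4 6-methylcarvone (C8 epimers), via lithium dienolate 3 (not isolated)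
Conditions: LiN(i-Pr)2, THF, −78 °C; then MeI, −78 to 0 °C
Reagents that add atoms: iodomethane (2), CI
Why: Kinetic deprotonation at the α′-methylene of carvone (future C8) and SN2 methylation of the cross-conjugated dienolate is a standard enolate alkylation that brings in C17; the new centre is planarised again in step 2, while C9 (H9 α) is carried over unchanged from (S)-carvone.

Step 2
Reactants: 4 6-methylcarvone; 5 allyl bromide
Product: 7 6-allyl-6-methylcarvone, via lithium dienolate 6 (not isolated)
Conditions: LiN(i-Pr)2, THF–DMPU, −78 to 0 °C; then allyl bromide, −78 °C to rt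
Reagents that add atoms: allyl bromide (5), C=CCBr
Why: In this second enolate alkylation the planar C8 enolate should be attacked by the reactive allylic halide on the face opposite the vicinal isopropenyl group on C9, so the C7 arm ends trans to C10 and C17 ends β (quaternary C8 set by 1,2-induction).

Step 3
Reactants: 7 6-allyl-6-methylcarvone
Product: 9 primary alcohol at C5, via alkyl(dicyclohexyl)borane 8 (not isolated)
Conditions: Cy2BH (from BH3·SMe2 and cyclohexene), THF, 0 °C; then NaBO3·4H2O, H2O, rt
Reagents that add atoms: sodium perborate, [Na+].[O-]OB=O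
Why: In this Brown hydroboration–oxidation the bulky dialkylborane should pick the monosubstituted allyl terminus over the crowded 1,1-disubstituted isopropenyl group and the hindered conjugated ketone, and perborate replaces alkaline peroxide to avoid Weitz–Scheffer epoxidation of the enone.

Step 4
Reactants: 9 primary alcohol at C5
Product: 10 aldehyde at C5
Conditions: Dess–Martin periodinane, CH2Cl2, 0 °C to rt
Reagents that add atoms: none
Why: Dess–Martin oxidation stops at the aldehyde under near-neutral conditions and leaves the alkenes and the enone untouched.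

Step 5
Reactants: 10 aldehyde at C5; 11 3-(triphenylphosphoranylidene)butan-2-one
Product: 12 bis-enone with the (E)-C4=C5 side chain
Conditions: toluene, 100 °C
Reagents that add atoms: 3-(triphenylphosphoranylidene)butan-2-one (11), CC(=O)C(C)=P(c1ccccc1)(c1ccccc1)c1ccccc1
Why: Wittig olefination with a ketone-stabilised ylide reacts only with the aldehyde (the C14 ketone is inert) and is E-selective, which places C6 trans to C3 as the cycloaddition requires.

Step 6
Reactants: 12 bis-enone
Product: 14 2-substituted acrolein (C20 aldehyde), via allylic alcohol 13 (not isolated)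
Conditions: SeO2 (cat.), t-BuOOH, CH2Cl2, rt; crude product then MnO2, CH2Cl2, rt
Reagents that add atoms: selenium dioxide, O=[Se]=O; tert-butyl hydroperoxide, CC(C)(C)OO
Why: SeO2 allylic oxidation (ene reaction, then [2,3]-shift) should engage the only electron-rich alkene, the isopropenyl group, at its methyl, because C9–H lies near the alkene plane and is shielded by quaternary C8; MnO2 then converges any allylic alcohol to the enal.

Step 7
Reactants: 14 2-substituted acrolein
Product: 15 2-substituted acrylic acid (C20 acid)
Conditions: NaClO2, NaH2PO4, 2-methyl-2-butene, t-BuOH–H2O, 0 °C to rt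
Reagents that add atoms: sodium chlorite, [Na+].[O-]Cl=O
Why: Pinnick oxidation converts α-methylene aldehydes into the acids without touching enones, and the alkene scavenger removes the hypochlorous acid that is formed.

Step 8
Reactants: 15 acrylic acid; 2 iodomethane
Product: 16 methyl acrylate
Conditions: MeI, K2CO3, DMF, rt
Reagents that add atoms: iodomethane (2), CI
Why: SN2 O-alkylation of the carboxylate needs only a weak base, which neither enolises the ketones nor adds to the acrylate.

Step 9
Reactants: 16 methyl acrylate
Product: 17 silyloxydiene acrylate (cycloaddition precursor)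
Conditions: TBSOTf, Et3N, CH2Cl2, −78 to 0 °C; filtration through Et3N-deactivated silica
Reagents that add atoms: tert-butyldimethylsilyl triflate, CC(C)(C)[Si](C)(C)OS(=O)(=O)C(F)(F)F
Why: Soft enolisation silylates the methyl ketone at its α′-methyl (C2) to give the cross-conjugated 2-silyloxydiene; the C14 ketone has no α-hydrogen (C8 is quaternary, C13 is sp2) and the ester is inert.

Step 10
Reactants: 17 silyloxydiene acrylate
Product: 18 trans-anti-trans tricycle
Conditions: toluene (0.01 M), BHT (cat.), base-washed sealed tube, 170 °C
Reagents that add atoms: none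
Why: This is a concerted but asynchronous normal-electron-demand [4+2] cycloaddition in which the nucleophilic diene terminus C2 (next to the silyloxy carbon C3) bonds to the acrylate β-carbon C1 and C5 bonds to C10, a pairing that the four-atom tether C6–C9 also imposes; the closest known reaction type is the thermal type 1 intramolecular Diels–Alder reaction of 1,7,9-decatrienes carrying a 2-silyloxydiene and an acrylate. Ring A closes as the new cyclohexene that contains both new bonds, and ring B closes in the fused mode through C5–C10 alone as the six-membered ring that holds the tether. C10 is controlled by the chair-like tether, which is anchored on ring C by the trans-diequatorial C7 and C10 arms (relay from C8 and C9): the only axial site at C10 points β, so C20 should end β and anti to H9. C5 is controlled by the endo orientation of the ester, which puts the tether exo; with the E-configured C4=C5 bond this places H5 α and trans to C20, and the C18 methyl on C4 is expected to add a steric penalty to the cis-fused alternative. The step needs periselectivity for the acrylate over the ring C enone and trans over cis fusion; the free terminal methylene C1 of the acrylate should outrun the trisubstituted C12=C13, whose use would demand an axial C7 arm and a bridged bicyclo[3.3.1] array. High dilution, a radical inhibitor and base-washed glass protect the acrylate and the silyl enol ether during heating.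

Step 11
Reactants: 18 trans-anti-trans tricycle
Product: 20 C14 enol triflate, via lithium enolate 19 (not isolated)
Conditions: LiBH(s-Bu)3, THF, −78 °C; then PhNTf2, −78 °C to rt
Reagents that add atoms: N-phenylbis(trifluoromethanesulfonimide), O=S(=O)(N(c1ccccc1)S(=O)(=O)C(F)(F)F)C(F)(F)F
Why: Conjugate hydride addition to the β-unsubstituted, carbonyl-hindered cyclohexenone followed by O-triflation of the regiodefined enolate fixes the C13=C14 position and masks the ring C carbonyl before the ester is reduced; the crowded angular ester and the silyl enol ether do not react at this temperature.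

Step 12
Reactants: 20 C14 enol triflate
Product: 21 C20 primary alcohol
Conditions: i-Bu2AlH (excess), CH2Cl2, −78 to 0 °C; aq. potassium sodium tartrate
Reagents that add atoms: none
Why: With ring C masked, the axial methyl ester is the only reducible group, and i-Bu2AlH reduces esters to primary alcohols in the presence of enol triflates and silyl enol ethers, with a non-acidic work-up.

Step 13
Reactants: 21 C20 primary alcohol
Product: 22 C20 imidazole-1-carboxylate
Conditions: 1,1′-carbonyldiimidazole, CH2Cl2, rt
Reagents that add atoms: 1,1′-carbonyldiimidazole, O=C(n1ccnc1)n1ccnc1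
Why: Acyl transfer from carbonyldiimidazole to the primary alcohol proceeds under neutral conditions that spare the silyl enol ether, and it installs C19 at the carboxyl oxidation level already bound to O–C20.

Step 14
Reactants: 22 C20 imidazole-1-carboxylate
Product: 24 3-keto 19,20-lactone, via sulfonium enolate 23 (not isolated)
Conditions: (Me2N)3S+ Me3SiF2− (TASF), THF (0.005 M), −78 to 0 °C; AcOH quench
Reagents that add atoms: none
Why: Fluoride desilylation frees the regiodefined C3–C4 enolate, which is C-acylated by the tethered acyl imidazole (Dieckmann-type enolate acylation) to close the six-membered lactone; the acyl carbon hangs from β-axial C20 and reaches only the β face of C4, which sets C4 (C19 β, C18 α), while O-acylation would need a strained bridged eight-membered ring and the weakly basic imidazolide cannot reopen the non-enolisable β-keto lactone as an alkoxide leaving group could.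

Step 15
Reactants: 24 3-keto 19,20-lactone
Product: 26 bis(enol triflate), via potassium enolate 25 (not isolated)
Conditions: KN(SiMe3)2, THF, −78 °C; then PhNTf2, −78 to 0 °C
Reagents that add atoms: N-phenylbis(trifluoromethanesulfonimide), O=S(=O)(N(c1ccccc1)S(=O)(=O)C(F)(F)F)C(F)(F)F
Why: The C3 ketone can enolise only towards C2 because C4 is quaternary, and O-triflation of such 4,4-disubstituted 3-keto terpenoid enolates is routine; a non-nucleophilic base avoids retro-Claisen cleavage.

Step 16
Reactants: 26 bis(enol triflate)
Product: 27 2,13-diene lactone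
Conditions: Pd(OAc)2 (cat.), PPh3, HCO2H, Et3N, DMF, 60 °C
Reagents that add atoms: none
Why: In this palladium-catalysed formate hydrogenolysis of enol triflates, oxidative addition to zerovalent palladium, formate exchange, decarboxylation and reductive elimination replace both OTf groups by H without moving either alkene, a process established for hindered 2,6,6-trisubstituted cyclohexenyl triflates.

Step 17
Reactants: 27 2,13-diene lactone
Product: 28 13-ene lactone
Conditions: H2 (1 atm), RhCl(PPh3)3 (cat.), benzene–EtOH, rt
Reagents that add atoms: none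
Why: Homogeneous hydrogenation with RhCl(PPh3)3 discriminates by substitution, so the cis-disubstituted C2=C3 should be saturated while the trisubstituted C13=C14 next to quaternary C8 stays; this completes the removal of the C3 oxygen and creates no stereocentre.

Step 18
Reactants: 29 2-hydroxy-5-methoxybenzaldehyde
Product: 30 2-(hydroxymethyl)-4-methoxyphenol
Conditions: NaBH4, MeOH, 0 °C
Reagents that add atoms: none
Why: Borohydride reduction of an aromatic aldehyde gives the salicyl alcohol that serves as the thermal quinone methide precursor.

Step 19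
Reactants: 28 13-ene lactone; 30 2-(hydroxymethyl)-4-methoxyphenol
Product: 32 cis-fused 6-methoxychroman, via o-quinone methide 31 (not isolated)
Conditions: 30 (excess, slow addition), o-dichlorobenzene, 180 °C
Reagents that add atoms: 2-(hydroxymethyl)-4-methoxyphenol (30), COc1ccc(O)c(CO)c1
Why: This is the inverse-electron-demand hetero-Diels–Alder reaction of a thermally generated o-quinone methide with a trisubstituted alkene, a reaction type known for terpene alkenes; the small methylene terminus bonds to the less substituted C14 and oxygen to C13, and the suprafacial addition should come from the α face because axial C17 shields the β face, which sets C13 (O α, C16 β) and C14 (C15 α, H β) together.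

Step 20
Reactants: 32 cis-fused 6-methoxychroman
Product: 33 hydroxy quinone
Conditions: (NH4)2Ce(NO3)6, MeCN–H2O, 0 °C
Reagents that add atoms: water, O
Why: In this oxidative dealkylation of a hydroquinone diether by tetravalent cerium, water attacks the two oxygenated ring carbons so the aryl–O bonds break; methanol leaves and the C13–O bond stays intact, which frees the tertiary alcohol with retention.

Step 21
Reactants: 33 hydroxy quinone
Product: 34 target CNP0148621.1
Conditions: Na2S2O4, THF–H2O, rt
Reagents that add atoms: none
Why: Dithionite reduction of the quinone to the hydroquinone runs under near-neutral conditions, which avoids acid-induced dehydration or re-closure to the chroman and touches no stereocentre.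

Compound list

1 | (S)-(+)-carvone | CC1=CC[C@@H](CC1=O)C(=C)C | starting material
2 | iodomethane | CI | starting material
3 | lithium cross-conjugated dienolate of 1 | CC1=CC[C@@H](C=C1[O-])C(=C)C.[Li+] | intermediate
4 | (5S)-6-methylcarvone, mixture of epimers at the methylated carbon (future C8) | CC1=CC[C@@H](C(C)C1=O)C(=C)C | intermediate
5 | allyl bromide | C=CCBr | starting material
6 | lithium dienolate of 4 (C8 planar) | CC1=CC[C@@H](C(C)=C1[O-])C(=C)C.[Li+] | intermediate
7 | (5R,6R)-6-allyl-2,6-dimethyl-5-(prop-1-en-2-yl)cyclohex-2-en-1-one; allyl trans and methyl cis to isopropenyl | C[C@@]1(CC=C)[C@@H](C(=C)C)CC=C(C)C1=O | intermediate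
8 | B-alkyl dicyclohexylborane from 7 (boron on C5) | C[C@@]1(CCCB(C2CCCCC2)C2CCCCC2)[C@@H](C(=C)C)CC=C(C)C1=O | intermediate
9 | 3-hydroxypropyl analogue of 7 (C7–C6–C5–OH on C8) | C[C@@]1(CCCO)[C@@H](C(=C)C)CC=C(C)C1=O | intermediate
10 | 3-oxopropyl analogue of 7 (C5 aldehyde) | C[C@@]1(CCC=O)[C@@H](C(=C)C)CC=C(C)C1=O | intermediate
11 | 3-(triphenylphosphoranylidene)butan-2-one | CC(=O)C(C)=P(c1ccccc1)(c1ccccc1)c1ccccc1 | starting material
12 | bis-enone: C8 arm CH2CH2CH=C(CH3)C(O)CH3 with (E)-C4=C5, isopropenyl on C9 | C[C@@]1(CC/C=C(C)/C(C)=O)[C@@H](C(=C)C)CC=C(C)C1=O | intermediate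
13 | allylic alcohol: 12 with C20 as CH2OH on C10 | C[C@@]1(CC/C=C(C)/C(C)=O)[C@@H](C(=C)CO)CC=C(C)C1=O | intermediate
14 | enal: 12 with C20 as CHO on C10(=C1H2) | C[C@@]1(CC/C=C(C)/C(C)=O)[C@@H](C(=C)C=O)CC=C(C)C1=O | intermediate
15 | acrylic acid: 12 with C20 as CO2H | C[C@@]1(CC/C=C(C)/C(C)=O)[C@@H](C(=C)C(=O)O)CC=C(C)C1=O | intermediate
16 | methyl acrylate: 12 with C20 as CO2Me | C[C@@]1(CC/C=C(C)/C(C)=O)[C@@H](C(=C)C(=O)OC)CC=C(C)C1=O | intermediate
17 | cycloaddition precursor: 16 with the methyl ketone as its C2=C3 TBS dienol ether | C[C@@]1(CC/C=C(C)/C(=C)O[Si](C)(C)C(C)(C)C)[C@@H](C(=C)C(=O)OC)CC=C(C)C1=O | intermediate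
18 | trans-anti-trans tricycle: CO2Me (C20) β on C10, H5 α, H9 α, C17 β, TBS enol ether C3=C4, enone C12=C13–C14=O | C[C@@]12CC[C@@H]3[C@](C(=O)OC)(CCC(O[Si](C)(C)C(C)(C)C)=C3C)[C@H]1CC=C(C)C2=O | intermediate
19 | lithium C13=C14 enolate of 12,13-dihydro-18 | C[C@@]12CC[C@@H]3[C@](C(=O)OC)(CCC(O[Si](C)(C)C(C)(C)C)=C3C)[C@H]1CCC(C)=C2[O-].[Li+] | intermediate
20 | C14 enol triflate (C13=C14) with C20 methyl ester and C3=C4 TBS enol ether | C[C@@]12CC[C@@H]3[C@](C(=O)OC)(CCC(O[Si](C)(C)C(C)(C)C)=C3C)[C@H]1CCC(C)=C2OS(=O)(=O)C(F)(F)F | intermediate
21 | C20 primary alcohol (β-CH2OH on C10) of 20 | C[C@@]12CC[C@@H]3[C@](CO)(CCC(O[Si](C)(C)C(C)(C)C)=C3C)[C@H]1CCC(C)=C2OS(=O)(=O)C(F)(F)F | intermediate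
22 | C20 imidazole-1-carboxylate of 21 | C[C@@]12CC[C@@H]3[C@](COC(=O)n4ccnc4)(CCC(O[Si](C)(C)C(C)(C)C)=C3C)[C@H]1CCC(C)=C2OS(=O)(=O)C(F)(F)F | intermediate
23 | tris(dimethylamino)sulfonium C3–C4 enolate from 22 | C[C@@]12CC[C@@H]3[C@](COC(=O)n4ccnc4)(CCC([O-])=C3C)[C@H]1CCC(C)=C2OS(=O)(=O)C(F)(F)F.CN(C)[S+](N(C)C)N(C)C | intermediate
24 | 3-keto 19,20-lactone: C19 β and C18 α on C4, C14 enol triflate | C[C@@]12CC[C@@H]3[C@]4(CCC(=O)[C@]3(C)C(=O)OC4)[C@H]1CCC(C)=C2OS(=O)(=O)C(F)(F)F | intermediate
25 | potassium C2=C3 enolate of 24 | C[C@@]12CC[C@@H]3[C@]4(CC=C([O-])[C@]3(C)C(=O)OC4)[C@H]1CCC(C)=C2OS(=O)(=O)C(F)(F)F.[K+] | intermediate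
26 | bis(enol triflate): C3–OTf (C2=C3) and C14–OTf (C13=C14) | C[C@@]12CC[C@@H]3[C@]4(CC=C(OS(=O)(=O)C(F)(F)F)[C@]3(C)C(=O)OC4)[C@H]1CCC(C)=C2OS(=O)(=O)C(F)(F)F | intermediate
27 | 2,13-diene 19,20-lactone | C[C@@]12CC[C@@H]3[C@]4(CC=C[C@]3(C)C(=O)OC4)[C@H]1CCC(C)=C2 | intermediate
28 | 13-ene 19,20-lactone (C13=C14 only) | C[C@@]12CC[C@@H]3[C@]4(CCC[C@]3(C)C(=O)OC4)[C@H]1CCC(C)=C2 | intermediate
29 | 2-hydroxy-5-methoxybenzaldehyde | COc1ccc(O)c(C=O)c1 | starting material
30 | 2-(hydroxymethyl)-4-methoxyphenol | COc1ccc(O)c(CO)c1 | intermediate
31 | 4-methoxy-6-methylidenecyclohexa-2,4-dien-1-one (o-quinone methide) | COC1=CC(=C)C(=O)C=C1 | intermediate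
32 | cis-fused 6-methoxychroman: aryl O α on C13, C16 β, C15 α on C14, H14 β | C[C@@]12CC[C@@H]3[C@]4(CCC[C@]3(C)C(=O)OC4)[C@H]1CC[C@](C)(Oc5ccc(OC)cc5C6)[C@@H]26 | intermediate
33 | hydroxy quinone: 13α-OH, C15 α carrying a 1,4-benzoquinon-2-yl group | C[C@@]12CC[C@@H]3[C@]4(CCC[C@]3(C)C(=O)OC4)[C@H]1CC[C@](C)(O)[C@@H]2CC5=CC(=O)C=CC5=O | intermediate
34 | CNP0148621.1: 13α-hydroxy-14α-(2,5-dihydroxybenzyl) 19,20-lactone | C[C@@]12CC[C@@H]3[C@]4(CCC[C@]3(C)C(=O)OC4)[C@H]1CC[C@](C)(O)[C@@H]2Cc1cc(O)ccc1O | target

Total step count: 21. Longest linear sequence: 20 steps (steps 1–17 and 19–21, from (S)-carvone).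

Steps most likely to fail

Step 10. The trans over cis preference may erode, the diene may add to the ring C enone, or the silyl enol ether may be lost on prolonged heating. The fallback replaces the pericyclic step by an anionic double Michael addition that forms the same two bonds. It sets out from 16. LiN(SiMe3)2 in Et2O–hexane at −78 °C converts the methyl ketone into its cross-conjugated dienolate. C2 then adds to C1 of the acrylate, and the resulting C10 ester enolate adds to C5 of the side-chain enone through the same chair-like tether. The resulting tricyclic lithium enolate F1 is silylated in the same flask with TBSCl–DMPU, and the route is rejoined at 18.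

Step 19. Self-condensation of the quinone methide may outrun its addition to the hindered alkene, so conversion of the valuable partner may stay low. The fallback forms the C14–C15 and C13–O bonds by a 1,3-dipolar cycloaddition. It sets out from 28.
- Commercial 2,5-dimethoxybenzaldehyde and NH2OH·HCl/NaOAc give 2,5-dimethoxybenzaldehyde oxime F2.
- PhI(OAc)2 oxidises F2 in the presence of 28 to 2,5-dimethoxybenzonitrile oxide F3.
- Suprafacial addition to the α face, with oxygen on the more substituted C13, should give the isoxazoline F4.
- N–O hydrogenolysis with hydrolysis of the imine (H2, Raney Ni, B(OH)3, MeOH–H2O, buffered to avoid epimerisation at C14) gives the β-hydroxy aryl ketone F5.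
- Hydrogenolysis of the aryl ketone (H2, Pd/C, EtOH–AcOH) gives the hydroquinone dimethyl ether F6.
- Oxidative demethylation with (NH4)2Ce(NO3)6 returns to the route at 33.

Step 14. The metal-free enolate may be protonated before it cyclises, may be acylated intermolecularly on oxygen, or the β-keto lactone may reopen. The fallback activates the electrophile instead of the nucleophile. It sets out from 21. Exchange with HC(OMe)3 (PPTS cat.) gives the mixed orthoformate F7. TMSOTf (cat.) in CH2Cl2 at −78 °C ionises F7 to a dialkoxycarbenium ion held on O–C20. The silyl enol ether traps this ion at the β face of C4 (Mukaiyama-type orthoester alkylation) to give the lactol methyl ether F8. Jones oxidation (CrO3, H2SO4, acetone) converts F8 into the lactone, and the route is rejoined at 24.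

Further compounds

F1 | step 10 | tricyclic lithium C3–C4 enolate (desilyl form of 18) | C[C@@]12CC[C@@H]3[C@](C(=O)OC)(CCC([O-])=C3C)[C@H]1CC=C(C)C2=O.[Li+]
F2 | step 19 | 2,5-dimethoxybenzaldehyde oxime | COc1ccc(OC)c(C=NO)c1
F3 | step 19 | 2,5-dimethoxybenzonitrile oxide | COc1ccc(OC)c(C#[N+][O-])c1
F4 | step 19 | isoxazoline: O α on C13, C15 (C=N) α on C14 | C[C@@]12CC[C@@H]3[C@]4(CCC[C@]3(C)C(=O)OC4)[C@H]1CC[C@](C)(ON=C5c6cc(OC)ccc6OC)[C@@H]25
F5 | step 19 | 13α-hydroxy 14α-(2,5-dimethoxybenzoyl) lactone | C[C@@]12CC[C@@H]3[C@]4(CCC[C@]3(C)C(=O)OC4)[C@H]1CC[C@](C)(O)[C@@H]2C(=O)c5cc(OC)ccc5OC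
F6 | step 19 | dimethyl ether of 34 | C[C@@]12CC[C@@H]3[C@]4(CCC[C@]3(C)C(=O)OC4)[C@H]1CC[C@](C)(O)[C@@H]2Cc5cc(OC)ccc5OC
F7 | step 14 | C20 dimethoxymethyl ether (mixed orthoformate) of 21 | C[C@@]12CC[C@@H]3[C@](COC(OC)OC)(CCC(O[Si](C)(C)C(C)(C)C)=C3C)[C@H]1CCC(C)=C2OS(=O)(=O)C(F)(F)F
F8 | step 14 | 3-keto 19,20-lactol methyl ether (C19 acetal epimers) | C[C@@]12CC[C@@H]3[C@]4(CCC(=O)[C@]3(C)C(OC)OC4)[C@H]1CCC(C)=C2OS(=O)(=O)C(F)(F)F
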